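Everything rests on disconnecting the C2–C3 bond of the dihydrofuran ring. The feature exploited is the cis pair of adjacent oxygenated carbons, C2 (bound to ring oxygen O1) and C3 (acyloxy), with a 1,1-disubstituted alkene on C2: this is the signature of a 2-borylallyl copper adding through its oxygen-bearing carbon to an ortho aldehyde. One copper-catalysed borylative cyclisation of a 2-(allenyloxy)benzaldehyde, whose C5 acetyl group is masked as a dioxolane, forms C2–C3, closes the furan ring, sets both ring stereocentres and leaves boron on the vinyl carbon as the handle for the formyl carbon. Methylation, ketone reduction, double acylation and allylic oxidation finish the route.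

Key step: step 5

Assumption: the (R,R) antipode of the bisphosphine Ph-BPE is taken to give the (2R,3R) series; this sense is assigned by analogy and, should it prove opposite, the (S,S) ligand is used with no other change.

Step 1
Reactants: 1 4'-hydroxyacetophenone; 2 ethylene glycol
Product: 3 4-(2-methyl-1,3-dioxolan-2-yl)phenol
Conditions: ethylene glycol (3 equiv), TsOH·H2O (2 mol%), toluene, reflux, Dean–Stark; NaHCO3 quench
Reagents that add atoms: ethylene glycol (2), OCCO
Why: Acid-catalysed ketalisation driven by azeotropic removal of water masks the enolisable methyl ketone, which would otherwise undergo aldol chemistry under the alkoxide conditions of steps 4 and 5 and compete as an electrophile in the key step; no stereocentre is formed.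

Step 2
Reactants: 3 4-(2-methyl-1,3-dioxolan-2-yl)phenol; 4 paraformaldehyde
Product: 6 2-hydroxy-5-(2-methyl-1,3-dioxolan-2-yl)benzaldehyde, via hydroxymethylphenol 5 (not isolated)
Conditions: MgCl2 (2 equiv), Et3N (4 equiv), (CH2O)n (6 equiv), MeCN, reflux; ice-cold aq. citric acid to pH 5, fast extraction
Reagents that add atoms: paraformaldehyde (4), C=O
Why: Casnati–Skattebøl ortho-formylation, in which the magnesium phenoxide delivers formaldehyde to the ortho position (para is blocked) and the resulting hydroxymethylphenol 5 is oxidised in the same flask by Oppenauer-type hydride transfer to a second formaldehyde, all under basic conditions that the ketal tolerates.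

Step 3
Reactants: 6 2-hydroxy-5-(2-methyl-1,3-dioxolan-2-yl)benzaldehyde; 7 propargyl bromide
Product: 8 5-(2-methyl-1,3-dioxolan-2-yl)-2-(prop-2-yn-1-yloxy)benzaldehyde
Conditions: propargyl bromide (1.2 equiv), K2CO3 (1.5 equiv), DMF, rt
Reagents that add atoms: propargyl bromide (7), C#CCBr
Why: Williamson ether synthesis, in which the carbonate-generated phenoxide displaces bromide from the primary propargylic halide by SN2 while aldehyde and ketal stay untouched.

Step 4
Reactants: 8 5-(2-methyl-1,3-dioxolan-2-yl)-2-(prop-2-yn-1-yloxy)benzaldehyde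
Product: 9 5-(2-methyl-1,3-dioxolan-2-yl)-2-(propa-1,2-dien-1-yloxy)benzaldehyde
Conditions: KOtBu (0.3 equiv), tBuOH–THF (1:4), 0 °C to rt; aq. NH4Cl; chromatography on Et3N-washed silica
Reagents that add atoms: none
Why: Base-catalysed propargyl-to-allenyl prototropic isomerisation, in which reversible deprotonation at the oxygen-bearing CH2 and reprotonation at the alkyne terminus give the aryloxyallene, while the non-enolisable aldehyde is inert to catalytic tert-butoxide buffered by tert-butanol.

Step 5
Reactants: 9 5-(2-methyl-1,3-dioxolan-2-yl)-2-(propa-1,2-dien-1-yloxy)benzaldehyde; 10 bis(pinacolato)diboron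
Product: 12 (2R,3R)-5-(2-methyl-1,3-dioxolan-2-yl)-2-[1-(4,4,5,5-tetramethyl-1,3,2-dioxaborolan-2-yl)ethenyl]-2,3-dihydro-1-benzofuran-3-ol (2,3-cis), via O-boryl ether 11 (not isolated)
Conditions: CuCl (5 mol%), (R,R)-Ph-BPE [1,2-bis((2R,5R)-2,5-diphenylphospholan-1-yl)ethane] (6 mol%), NaOtBu (10 mol%), B2pin2 (1.1 equiv), THF, 0 °C to rt, slow addition of 9; aq. NH4Cl work-up
Reagents that add atoms: bis(pinacolato)diboron (10), CC1(C)OB(OC1(C)C)B1OC(C)(C)C(C)(C)O1
Why: The ligated copper tert-butoxide and B2pin2 give a copper–boryl species of monovalent copper that adds across the terminal C=C of the aryloxyallene with boron on the central carbon; the catalyst-bound 2-borylallyl copper then adds through its oxygen-bearing carbon to the ortho aldehyde, and the copper alkoxide is borylated by B2pin2 to release O-boryl ether 11 and regenerate the copper–boryl species. The closest known reaction type is the copper-catalysed borylative coupling and cyclisation of allenes with carbonyl groups (borylcupration followed by allyl addition). The dihydrofuran ring closes by 5-exo-trig attack on the C=O. C2 and C3 are formed together in a closed six-membered transition state fused to the nascent five-membered ring; this fusion can only be cis on the nearly planar benzo-fused ring, so the C3 oxygen and the C2 alkenyl group land on the same face (relative control by the short tether, reached only from the allyl geometry with aryloxy cis to the copper-bearing CH2), while the aldehyde face attacked, and so the absolute (2R,3R) sense, is set by the chiral bisphosphine. The step needs chemoselective borylcupration of the allene over addition of the copper–boryl species to the aldehyde, which the phosphine ligand, the electron-rich allene and slow substrate addition should secure. It also needs attack through the oxygen-bearing terminus instead of CH2, which the six-membered transition state and the five-membered ring size enforce, and the ketal keeps the acetyl carbon out of play.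

Step 6
Reactants: 12 (2R,3R)-5-(2-methyl-1,3-dioxolan-2-yl)-2-[1-(4,4,5,5-tetramethyl-1,3,2-dioxaborolan-2-yl)ethenyl]-2,3-dihydro-1-benzofuran-3-ol; 13 iodomethane
Product: 15 1-[(2R,3R)-3-hydroxy-2-(prop-1-en-2-yl)-2,3-dihydro-1-benzofuran-5-yl]ethan-1-one, via isopropenyl ketal 14 (not isolated)
Conditions: MeI (3 equiv), Pd2(dba)3 (2.5 mol%), P(o-tol)3 (10 mol%), K2CO3 (3 equiv), DMF–H2O (9:1), 50 °C, sealed vessel; then PPTS (20 mol%), acetone–H2O, rt
Reagents that add atoms: iodomethane (13), CI; water, O
Why: Suzuki–Miyaura coupling of the alkenyl pinacol boronate with the methyl–palladium iodide formed by oxidative addition of iodomethane to zerovalent palladium replaces boron by methyl without touching C2 or C3, and the very labile para-alkoxyaryl ketal is then hydrolysed under acid too weak to ionise the C3 alcohol.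

Step 7
Reactants: 15 1-[(2R,3R)-3-hydroxy-2-(prop-1-en-2-yl)-2,3-dihydro-1-benzofuran-5-yl]ethan-1-one
Product: 16 (2R,3R)-5-[(1R)-1-hydroxyethyl]-2-(prop-1-en-2-yl)-2,3-dihydro-1-benzofuran-3-ol
Conditions: RuCl(p-cymene)[(R,R)-TsDPEN] (1 mol%), HCO2H–Et3N (5:2), EtOAc, rt
Reagents that add atoms: none
Why: Noyori asymmetric transfer hydrogenation, in which the (R,R)-TsDPEN ruthenium hydride differentiates aryl from methyl and should deliver hydride to the ketone face that gives the (R)-carbinol under catalyst control, without reducing the isopropenyl group or disturbing the remote ring stereocentres.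

Step 8
Reactants: 16 (2R,3R)-5-[(1R)-1-hydroxyethyl]-2-(prop-1-en-2-yl)-2,3-dihydro-1-benzofuran-3-ol; 17 3-methylbutanoic anhydride (isovaleric anhydride)
Product: 19 (1R)-1-[(2R,3R)-3-(3-methylbutanoyloxy)-2-(prop-1-en-2-yl)-2,3-dihydro-1-benzofuran-5-yl]ethyl 3-methylbutanoate, via side-chain monoester 18 (not isolated)
Conditions: isovaleric anhydride (3 equiv), Et3N (4 equiv), DMAP (0.1 equiv), CH2Cl2, 0 °C to rt
Reagents that add atoms: 3-methylbutanoic anhydride (17), CC(C)CC(=O)OC(=O)CC(C)C
Why: DMAP-catalysed acylation of both secondary alcohols (the unhindered side-chain carbinol is expected to react first, then the C3 alcohol) proceeds at oxygen with retention at both carbinol carbons, under mild base that should not provoke elimination toward the benzofuran.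

Step 9
Reactants: 19 (1R)-1-[(2R,3R)-3-(3-methylbutanoyloxy)-2-(prop-1-en-2-yl)-2,3-dihydro-1-benzofuran-5-yl]ethyl 3-methylbutanoate
Product: 21 (1R)-1-[(2R,3R)-3-(3-methylbutanoyloxy)-2-(3-oxoprop-1-en-2-yl)-2,3-dihydro-1-benzofuran-5-yl]ethyl 3-methylbutanoate (CNP0316116.1), via allylic alcohol 20 (not isolated)
Conditions: SeO2 (0.5 equiv), tBuOOH (3 equiv, decane solution), CH2Cl2, rt; aqueous wash; then MnO2 (15 equiv), CH2Cl2, rt
Reagents that add atoms: selenium dioxide, O=[Se]=O (transfers the oxygen); tert-butyl hydroperoxide, CC(C)(C)OO (reoxidant and net oxygen source)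
Why: Riley allylic oxidation (ene reaction of SeO2, then [2,3]-sigmatropic shift) should functionalise the methyl group of the 1,1-disubstituted alkene in preference to the oxygen-bearing C2–H, and MnO2 then oxidises only the primary allylic alcohol 20 to the enal under neutral conditions that leave both esters and all three stereocentres alone.

Compound list
1 | 4'-hydroxyacetophenone | CC(=O)c1ccc(O)cc1 | starting material
2 | ethylene glycol | OCCO | starting material
3 | 4-(2-methyl-1,3-dioxolan-2-yl)phenol | CC1(OCCO1)c1ccc(O)cc1 | intermediate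
4 | paraformaldehyde (drawn as the monomer formaldehyde) | C=O | starting material
5 | 2-(hydroxymethyl)-4-(2-methyl-1,3-dioxolan-2-yl)phenol (present as its magnesium phenoxide, not isolated) | OCc1cc(ccc1O)C1(C)OCCO1 | intermediate
6 | 2-hydroxy-5-(2-methyl-1,3-dioxolan-2-yl)benzaldehyde | O=Cc1cc(ccc1O)C1(C)OCCO1 | intermediate
7 | propargyl bromide | C#CCBr | starting material
8 | 5-(2-methyl-1,3-dioxolan-2-yl)-2-(prop-2-yn-1-yloxy)benzaldehyde | C#CCOc1ccc(C2(C)OCCO2)cc1C=O | intermediate
9 | 5-(2-methyl-1,3-dioxolan-2-yl)-2-(propa-1,2-dien-1-yloxy)benzaldehyde | C=C=COc1ccc(C2(C)OCCO2)cc1C=O | intermediate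
10 | bis(pinacolato)diboron | CC1(C)OB(OC1(C)C)B1OC(C)(C)C(C)(C)O1 | starting material
11 | 2-{[(2R,3R)-5-(2-methyl-1,3-dioxolan-2-yl)-2-[1-(4,4,5,5-tetramethyl-1,3,2-dioxaborolan-2-yl)ethenyl]-2,3-dihydro-1-benzofuran-3-yl]oxy}-4,4,5,5-tetramethyl-1,3,2-dioxaborolane (2,3-cis, not isolated) | C=C(B1OC(C)(C)C(C)(C)O1)[C@H]1Oc2ccc(C3(C)OCCO3)cc2[C@H]1OB1OC(C)(C)C(C)(C)O1 | intermediate
12 | (2R,3R)-5-(2-methyl-1,3-dioxolan-2-yl)-2-[1-(4,4,5,5-tetramethyl-1,3,2-dioxaborolan-2-yl)ethenyl]-2,3-dihydro-1-benzofuran-3-ol (2,3-cis) | C=C(B1OC(C)(C)C(C)(C)O1)[C@H]1Oc2ccc(C3(C)OCCO3)cc2[C@H]1O | intermediate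
13 | iodomethane | CI | starting material
14 | (2R,3R)-5-(2-methyl-1,3-dioxolan-2-yl)-2-(prop-1-en-2-yl)-2,3-dihydro-1-benzofuran-3-ol (2,3-cis, not isolated) | C=C(C)[C@H]1Oc2ccc(C3(C)OCCO3)cc2[C@H]1O | intermediate
15 | 1-[(2R,3R)-3-hydroxy-2-(prop-1-en-2-yl)-2,3-dihydro-1-benzofuran-5-yl]ethan-1-one | C=C(C)[C@H]1Oc2ccc(C(C)=O)cc2[C@H]1O | intermediate
16 | (2R,3R)-5-[(1R)-1-hydroxyethyl]-2-(prop-1-en-2-yl)-2,3-dihydro-1-benzofuran-3-ol | C=C(C)[C@H]1Oc2ccc([C@@H](C)O)cc2[C@H]1O | intermediate
17 | 3-methylbutanoic anhydride (isovaleric anhydride) | CC(C)CC(=O)OC(=O)CC(C)C | starting material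
18 | (1R)-1-[(2R,3R)-3-hydroxy-2-(prop-1-en-2-yl)-2,3-dihydro-1-benzofuran-5-yl]ethyl 3-methylbutanoate (not isolated) | C=C(C)[C@H]1Oc2ccc([C@@H](C)OC(=O)CC(C)C)cc2[C@H]1O | intermediate
19 | (1R)-1-[(2R,3R)-3-(3-methylbutanoyloxy)-2-(prop-1-en-2-yl)-2,3-dihydro-1-benzofuran-5-yl]ethyl 3-methylbutanoate | C=C(C)[C@H]1Oc2ccc([C@@H](C)OC(=O)CC(C)C)cc2[C@H]1OC(=O)CC(C)C | intermediate
20 | (1R)-1-[(2R,3R)-2-(3-hydroxyprop-1-en-2-yl)-3-(3-methylbutanoyloxy)-2,3-dihydro-1-benzofuran-5-yl]ethyl 3-methylbutanoate (not isolated) | C=C(CO)[C@H]1Oc2ccc([C@@H](C)OC(=O)CC(C)C)cc2[C@H]1OC(=O)CC(C)C | intermediate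
21 | (1R)-1-[(2R,3R)-3-(3-methylbutanoyloxy)-2-(3-oxoprop-1-en-2-yl)-2,3-dihydro-1-benzofuran-5-yl]ethyl 3-methylbutanoate (CNP0316116.1) | C=C(C=O)[C@H]1Oc2ccc([C@@H](C)OC(=O)CC(C)C)cc2[C@H]1OC(=O)CC(C)C | target

Total step count: 9 steps.
Longest linear sequence: 9 steps, from 4'-hydroxyacetophenone (1) to 21.

Steps most likely to fail

Step 5. The ligand-controlled allyl addition may give insufficient facial selectivity, or the copper–boryl species may add to the aldehyde or the allyl copper may be protonated before ring closure. The fallback sets out from 9 and returns at 14. Ni(cod)2 (10 mol%, zerovalent nickel) with Me2Zn in THF at 0 °C should effect the known alkylative cyclisation of allenyl aldehydes with organozincs. A nickelacycle forms the same C2–C3 bond with cis geometry and delivers the methyl group to the central allene carbon, giving racemic cis-5-(2-methyl-1,3-dioxolan-2-yl)-2-(prop-1-en-2-yl)-2,3-dihydro-1-benzofuran-3-ol F1. Kinetic resolution with immobilised Candida antarctica lipase B and vinyl acetate in MTBE should acetylate one antipode, expected from the usual lipase preference to be the (2S,3S) one, giving (2S,3S)-5-(2-methyl-1,3-dioxolan-2-yl)-2-(prop-1-en-2-yl)-2,3-dihydro-1-benzofuran-3-yl acetate F2, which is removed by chromatography. The unreacted (2R,3R) alcohol is 14, which is hydrolysed to 15 as in the second stage of step 6; the assignment of the antipodes must be confirmed.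

Step 9. The allylic C–H oxidation may be incomplete or over-run, and the acidic selenium stage may ionise the benzylic esters or drive aromatisation to the benzofuran. The fallback sets out from 12 and returns at 21; it carries the vinyl carbon as an iodide and introduces the formyl carbon from carbon monoxide. Iododeboronation of 12 (NaOMe, then I2, THF–MeOH, −78 to 0 °C) should give (2S,3R)-2-(1-iodoethenyl)-5-(2-methyl-1,3-dioxolan-2-yl)-2,3-dihydro-1-benzofuran-3-ol F3 (same cis geometry; the C2 descriptor changes only because iodine raises the priority of the vinyl carbon). PPTS in acetone–H2O gives 1-[(2S,3R)-3-hydroxy-2-(1-iodoethenyl)-2,3-dihydro-1-benzofuran-5-yl]ethan-1-one F4. Transfer hydrogenation as in step 7 gives (2S,3R)-5-[(1R)-1-hydroxyethyl]-2-(1-iodoethenyl)-2,3-dihydro-1-benzofuran-3-ol F5. Acylation as in step 8 passes through (1R)-1-[(2S,3R)-3-hydroxy-2-(1-iodoethenyl)-2,3-dihydro-1-benzofuran-5-yl]ethyl 3-methylbutanoate F6 to (1R)-1-[(2S,3R)-2-(1-iodoethenyl)-3-(3-methylbutanoyloxy)-2,3-dihydro-1-benzofuran-5-yl]ethyl 3-methylbutanoate F7. Palladium-catalysed reductive carbonylation of the vinyl iodide (Pd(PPh3)4, CO at 1–3 atm, slow addition of Bu3SnH, THF, 50 °C) should then give the enal 21 directly.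

Step 4. The propargylic carbanion or the alkoxide may attack the ortho formyl group under base, and the allenyl ether may hydrolyse on acidic silica. The fallback sets out from 8 and returns at 9 by a redox detour that keeps the aldehyde out of the basic step. NaBH4 in MeOH at 0 °C gives [5-(2-methyl-1,3-dioxolan-2-yl)-2-(prop-2-yn-1-yloxy)phenyl]methanol F8. The same KOtBu isomerisation gives [5-(2-methyl-1,3-dioxolan-2-yl)-2-(propa-1,2-dien-1-yloxy)phenyl]methanol F9. Neutral benzylic oxidation with MnO2 in CH2Cl2 then returns 9.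

Further compounds
F1 | step 5 | racemic cis-5-(2-methyl-1,3-dioxolan-2-yl)-2-(prop-1-en-2-yl)-2,3-dihydro-1-benzofuran-3-ol (both enantiomers) | C=C(C)[C@H]1Oc2ccc(C3(C)OCCO3)cc2[C@H]1O.C=C(C)[C@@H]1Oc2ccc(C3(C)OCCO3)cc2[C@@H]1O
F2 | step 5 | (2S,3S)-5-(2-methyl-1,3-dioxolan-2-yl)-2-(prop-1-en-2-yl)-2,3-dihydro-1-benzofuran-3-yl acetate | C=C(C)[C@@H]1Oc2ccc(C3(C)OCCO3)cc2[C@@H]1OC(C)=O
F3 | step 9 | (2S,3R)-2-(1-iodoethenyl)-5-(2-methyl-1,3-dioxolan-2-yl)-2,3-dihydro-1-benzofuran-3-ol | C=C(I)[C@H]1Oc2ccc(C3(C)OCCO3)cc2[C@H]1O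
F4 | step 9 | 1-[(2S,3R)-3-hydroxy-2-(1-iodoethenyl)-2,3-dihydro-1-benzofuran-5-yl]ethan-1-one | C=C(I)[C@H]1Oc2ccc(C(C)=O)cc2[C@H]1O
F5 | step 9 | (2S,3R)-5-[(1R)-1-hydroxyethyl]-2-(1-iodoethenyl)-2,3-dihydro-1-benzofuran-3-ol | C=C(I)[C@H]1Oc2ccc([C@@H](C)O)cc2[C@H]1O
F6 | step 9 | (1R)-1-[(2S,3R)-3-hydroxy-2-(1-iodoethenyl)-2,3-dihydro-1-benzofuran-5-yl]ethyl 3-methylbutanoate | C=C(I)[C@H]1Oc2ccc([C@@H](C)OC(=O)CC(C)C)cc2[C@H]1O
F7 | step 9 | (1R)-1-[(2S,3R)-2-(1-iodoethenyl)-3-(3-methylbutanoyloxy)-2,3-dihydro-1-benzofuran-5-yl]ethyl 3-methylbutanoate | C=C(I)[C@H]1Oc2ccc([C@@H](C)OC(=O)CC(C)C)cc2[C@H]1OC(=O)CC(C)C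
F8 | step 4 | [5-(2-methyl-1,3-dioxolan-2-yl)-2-(prop-2-yn-1-yloxy)phenyl]methanol | C#CCOc1ccc(C2(C)OCCO2)cc1CO
F9 | step 4 | [5-(2-methyl-1,3-dioxolan-2-yl)-2-(propa-1,2-dien-1-yloxy)phenyl]methanol | C=C=COc1ccc(C2(C)OCCO2)cc1CO
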